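The route rests on forming two bonds on adjacent ring A carbons at once: the bond from carbon 1 to the butanoyl carbonyl and the bond from carbon 2 to its hydroxyl oxygen. This vicinal acyl/oxygen pair lies between the methyl on carbon 3 and the oxygen on carbon 6. An aryne spanning carbons 1 and 2, released by fluoride from a 2-silylaryl triflate, inserts into the C–O bond of butanoic acid, so ketone and phenol arrive in one operation. The precursor is the complete diarylmethane carrying SiMe3 on carbon 1, triflate on carbon 2 and benzyl ethers on the carbon 6 oxygen and all three ring B oxygens.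

Key step: step 12

Numbering used below: in ring A, carbon 1 bears the butanoyl group, carbon 2 the adjacent hydroxyl, carbon 3 the methyl, carbon 4 the methoxy group, carbon 5 the CH2 bridge and carbon 6 the second hydroxyl. In ring B, carbon 1 bears the bridge, carbons 2, 4 and 6 the hydroxyls, carbon 3 the methyl and carbon 5 the acetyl group.

Remark on the chemistry: the target has no stereocentre, so no stereocontrol is required; the three starting materials are taken as purchased.

Step 1
Reactants: 1 3-methoxy-2-methylphenol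
Product: 2 3-methoxy-2-methylphenyl propan-2-ylcarbamate
Conditions: i-PrNCO, Et3N (cat.), CH2Cl2, rt
Reagents that add atoms: isopropyl isocyanate, CC(C)N=C=O
Why: Base-catalysed carbamoylation of the phenol caps the oxygen of the future ring A carbon 2 as an N-isopropyl carbamate, which keeps it distinct from the oxygen introduced next, later directs lithiation to the future carbon 1 and can be removed by mild base-induced elimination.

Step 2
Reactants: 2 3-methoxy-2-methylphenyl propan-2-ylcarbamate
Product: 4 5-hydroxy-3-methoxy-2-methylphenyl propan-2-ylcarbamate, via aryl pinacol boronate 3 (not isolated)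
Conditions: [Ir(OMe)(cod)]2 (1.5 mol %), dtbpy (3 mol %), B2pin2, THF, 80 °C; then KHSO5 (as 2KHSO5·KHSO4·K2SO4), acetone–H2O, rt
Reagents that add atoms: bis(pinacolato)diboron, CC1(C)OB(OC1(C)C)B1OC(C)(C)C(C)(C)O1 (boron is carried only by 3); potassium peroxymonosulfate, [K+].[O-]S(=O)(=O)OO (source of the new oxygen)
Why: Sterically governed iridium-catalysed aromatic C–H borylation should attack the only ring hydrogen without an ortho substituent (the future ring A carbon 6), and peroxymonosulfate oxidation of the C–B bond then gives the phenol at the same carbon.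

Step 3
Reactants: 4 5-hydroxy-3-methoxy-2-methylphenyl propan-2-ylcarbamate
Product: 5 5-(benzyloxy)-3-methoxy-2-methylphenyl propan-2-ylcarbamate
Conditions: BnBr, K2CO3, acetone, rt
Reagents that add atoms: benzyl bromide, BrCc1ccccc1
Why: Williamson etherification of the only free phenol under mild carbonate conditions, which should leave the N–H carbamate intact.

Step 4
Reactants: 5 5-(benzyloxy)-3-methoxy-2-methylphenyl propan-2-ylcarbamate
Product: 9 3-(benzyloxy)-2-bromo-5-methoxy-6-methylphenyl propan-2-ylcarbamate, via N-silyl carbamate 6 (not isolated), via aryllithium 7 (not isolated), via N-silyl bromo carbamate 8 (not isolated)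
Conditions: TBSOTf, TMEDA, Et2O, 0 °C to rt; n-BuLi, TMEDA, −78 °C; BrCl2C–CCl2Br, −78 °C to rt; aq. NaHSO4
Reagents that add atoms: 1,2-dibromotetrachloroethane, ClC(Cl)(Br)C(Cl)(Cl)Br; tert-butyldimethylsilyl trifluoromethanesulfonate, CC(C)(C)[Si](C)(C)OS(=O)(=O)C(F)(F)F (silyl group is carried only by 6, 7 and 8)
Why: Directed ortho-metalation, in which the N-silylated carbamate (the strongest director present) and the benzyloxy group together steer n-BuLi to the hydrogen between them (carbon 1 of ring A) and not to carbon 5 beside the weaker methoxy director; the aryllithium then takes bromine from the polyhaloethane.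

Step 5
Reactants: 9 3-(benzyloxy)-2-bromo-5-methoxy-6-methylphenyl propan-2-ylcarbamate
Product: 10 3-(benzyloxy)-2-bromo-5-methoxy-6-methylphenol
Conditions: DBU, Et2NH, MeCN, 40 °C; aq. HCl work-up
Reagents that add atoms: none
Why: Conjugate-base elimination of the N-monosubstituted aryl carbamate (N–H deprotonation, loss of phenoxide, capture of isopropyl isocyanate by Et2NH) should free the phenol on carbon 2 of ring A without touching bromide or benzyl ether.

Step 6
Reactants: 11 2,4,6-trihydroxytoluene
Product: 13 2,4,6-trihydroxy-3-methylbenzaldehyde, via iminium chloride 12 (not isolated)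
Conditions: POCl3, DMF, EtOAc, 0 °C to rt; then H2O, 60 °C
Reagents that add atoms: N,N-dimethylformamide, CN(C)C=O (formyl carbon); water, O (formyl oxygen)
Why: Vilsmeier–Haack formylation of the phloroglucinol nucleus, whose two free positions are equivalent and whose first formyl group deactivates the ring against a second attack.

Step 7
Reactants: 13 2,4,6-trihydroxy-3-methylbenzaldehyde
Product: 14 3-acetyl-2,4,6-trihydroxy-5-methylbenzaldehyde
Conditions: AcCl, TiCl4, CH2Cl2, 0 °C to rt; aq. HCl
Reagents that add atoms: acetyl chloride, CC(=O)Cl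
Why: Friedel–Crafts acylation at the single remaining ring carbon, which three hydroxyl groups keep nucleophilic despite the formyl group.

Step 8
Reactants: 14 3-acetyl-2,4,6-trihydroxy-5-methylbenzaldehyde
Product: 15 3-acetyl-2,4,6-tris(benzyloxy)-5-methylbenzaldehyde
Conditions: BnBr, K2CO3, DMF, 60 °C
Reagents that add atoms: benzyl bromide, BrCc1ccccc1
Why: Exhaustive Williamson O-benzylation in a dipolar aprotic solvent, where O-alkylation prevails and C-benzylation would require dearomatisation because every ring carbon is substituted.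

Step 9
Reactants: 15 3-acetyl-2,4,6-tris(benzyloxy)-5-methylbenzaldehyde
Product: 16 1-[2,4,6-tris(benzyloxy)-3-(hydroxymethyl)-5-methylphenyl]ethan-1-one
Conditions: NaBH4, THF–MeOH, −20 to 0 °C
Reagents that add atoms: none
Why: Chemoselective borohydride reduction, in which the aldehyde reacts quickly at low temperature while the methyl ketone, twisted and shielded by two ortho benzyloxy groups, should react far more slowly.

Step 10
Reactants: 10 3-(benzyloxy)-2-bromo-5-methoxy-6-methylphenol; 16 1-[2,4,6-tris(benzyloxy)-3-(hydroxymethyl)-5-methylphenyl]ethan-1-one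
Product: 17 1-[2,4,6-tris(benzyloxy)-3-{[6-(benzyloxy)-5-bromo-4-hydroxy-2-methoxy-3-methylphenyl]methyl}-5-methylphenyl]ethan-1-one
Conditions: BF3·OEt2, CH2Cl2, −20 to 0 °C
Reagents that add atoms: none
Why: Friedel–Crafts benzylation, in which the Lewis acid ionises the trialkoxybenzylic alcohol to a stabilised benzylic cation that attacks carbon 5 of ring A, the only unsubstituted ring carbon of 10 and para to its free hydroxyl, while the bromine on carbon 1 blocks the competing site.

Step 11
Reactants: 17 1-[2,4,6-tris(benzyloxy)-3-{[6-(benzyloxy)-5-bromo-4-hydroxy-2-methoxy-3-methylphenyl]methyl}-5-methylphenyl]ethan-1-one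
Product: 22 4-{[3-acetyl-2,4,6-tris(benzyloxy)-5-methylphenyl]methyl}-3-(benzyloxy)-5-methoxy-6-methyl-2-(trimethylsilyl)phenyl trifluoromethanesulfonate, via bis-silyl ether 18 (not isolated), via aryllithium 19 (not isolated), via lithium phenoxide 20 (not isolated), via enol ether triflate 21 (not isolated)
Conditions: TMSOTf, Et3N, CH2Cl2, 0 °C; hexane extraction, filtration; t-BuLi, THF, −78 °C; PhNTf2, −78 °C to rt; 1 M HCl, THF, 0 °C
Reagents that add atoms: trimethylsilyl trifluoromethanesulfonate, C[Si](C)(C)OS(=O)(=O)C(F)(F)F (SiMe3 that ends on carbon 1 of ring A); N-phenylbis(trifluoromethanesulfonimide), O=S(=O)(N(c1ccccc1)S(=O)(=O)C(F)(F)F)C(F)(F)F (SO2CF3 group)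
Why: Retro-Brook route to 2-silylaryl triflates: phenol and ketone are both O-silylated (the ketone as its enol ether, so it offers neither an electrophilic carbonyl nor acidic hydrogens), bromine–lithium exchange at carbon 1 of ring A triggers 1,3 oxygen-to-carbon migration of the silyl group from the carbon 2 oxygen, the freed phenoxide is triflated by PhNTf2 and dilute acid returns the ketone.

Step 12
Reactants: 22 4-{[3-acetyl-2,4,6-tris(benzyloxy)-5-methylphenyl]methyl}-3-(benzyloxy)-5-methoxy-6-methyl-2-(trimethylsilyl)phenyl trifluoromethanesulfonate; 23 butanoic acid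
Product: 25 1-[3-{[3-acetyl-2,4,6-tris(benzyloxy)-5-methylphenyl]methyl}-2-(benzyloxy)-6-hydroxy-4-methoxy-5-methylphenyl]butan-1-one, via aryne 24 (not isolated)
Conditions: 23 (1 equiv), CsF (4 equiv), THF, 125 °C, sealed tube
Reagents that add atoms: none
Why: Fluoride attacks the silicon on carbon 1 of ring A and triflate leaves from carbon 2 to give aryne 24; caesium butanoate formed in the flask adds through oxygen to carbon 2, and the aryl anion on carbon 1 attacks the neighbouring ester carbonyl through a four-membered alkoxide that opens to the ortho-acyl phenoxide, so the bonds from carbon 2 to oxygen and from carbon 1 to the carbonyl carbon form together. The closest known reaction is the CsF-mediated insertion of arynes from 2-(trimethylsilyl)aryl triflates into the C–O bond of carboxylic acids, which gives ortho-hydroxyaryl ketones in hot THF. No ring remains in the product (the four-membered ring is a transient formed by 4-exo-trig attack and reopened) and no stereocentre is created. The selectivity needed is regiochemical: the inductively withdrawing benzyloxy group on carbon 6 polarises the aryne so that oxygen adds at the distal carbon 2 and the anion sits on carbon 1 beside that oxygen substituent, as is general for 3-alkoxyarynes, and the small methyl on carbon 3 should not override this. Chemoselectivity is secured because ring A has no other free position, every phenol is benzylated so no O–H competes for the aryne, the acid is held at one equivalent so that little proton source remains to quench the aryl anion, and the only carbonyl within reach of the aryl anion is the ester just formed, the ring B acetyl being shielded by two ortho benzyloxy groups.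

Step 13
Reactants: 25 1-[3-{[3-acetyl-2,4,6-tris(benzyloxy)-5-methylphenyl]methyl}-2-(benzyloxy)-6-hydroxy-4-methoxy-5-methylphenyl]butan-1-one
Product: 26 1-{3-[(3-acetyl-2,4,6-trihydroxy-5-methylphenyl)methyl]-2,6-dihydroxy-4-methoxy-5-methylphenyl}butan-1-one
Conditions: H2 (1 atm), Pd/C, EtOAc–MeOH, rt
Reagents that add atoms: none
Why: Catalytic hydrogenolysis of the four aryl benzyl ethers, under which the two hydrogen-bonded ortho-hydroxyaryl ketones and the heteroatom-free diarylmethane bridge should survive.

Compound list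
1 | 3-methoxy-2-methylphenol | COc1cccc(O)c1C | starting material
2 | 3-methoxy-2-methylphenyl propan-2-ylcarbamate | COc1cccc(OC(=O)NC(C)C)c1C | intermediate
3 | 3-methoxy-2-methyl-5-(4,4,5,5-tetramethyl-1,3,2-dioxaborolan-2-yl)phenyl propan-2-ylcarbamate | COc1cc(B2OC(C)(C)C(C)(C)O2)cc(OC(=O)NC(C)C)c1C | intermediate
4 | 5-hydroxy-3-methoxy-2-methylphenyl propan-2-ylcarbamate | COc1cc(O)cc(OC(=O)NC(C)C)c1C | intermediate
5 | 5-(benzyloxy)-3-methoxy-2-methylphenyl propan-2-ylcarbamate | COc1cc(OCc2ccccc2)cc(OC(=O)NC(C)C)c1C | intermediate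
6 | 5-(benzyloxy)-3-methoxy-2-methylphenyl N-[tert-butyl(dimethyl)silyl]-N-propan-2-ylcarbamate | COc1cc(OCc2ccccc2)cc(OC(=O)N(C(C)C)[Si](C)(C)C(C)(C)C)c1C | intermediate
7 | aryllithium of 6, lithiated at the ring carbon between the carbamate and benzyloxy oxygens (carbon 1 of ring A) | COc1cc(OCc2ccccc2)c([Li])c(OC(=O)N(C(C)C)[Si](C)(C)C(C)(C)C)c1C | intermediate
8 | 3-(benzyloxy)-2-bromo-5-methoxy-6-methylphenyl N-[tert-butyl(dimethyl)silyl]-N-propan-2-ylcarbamate | COc1cc(OCc2ccccc2)c(Br)c(OC(=O)N(C(C)C)[Si](C)(C)C(C)(C)C)c1C | intermediate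
9 | 3-(benzyloxy)-2-bromo-5-methoxy-6-methylphenyl propan-2-ylcarbamate | COc1cc(OCc2ccccc2)c(Br)c(OC(=O)NC(C)C)c1C | intermediate
10 | 3-(benzyloxy)-2-bromo-5-methoxy-6-methylphenol | COc1cc(OCc2ccccc2)c(Br)c(O)c1C | intermediate
11 | 2,4,6-trihydroxytoluene (2-methylbenzene-1,3,5-triol) | Cc1c(O)cc(O)cc1O | starting material
12 | N-[(2,4,6-trihydroxy-3-methylphenyl)methylidene]-N-methylmethanaminium chloride | Cc1c(O)cc(O)c(C=[N+](C)C)c1O.[Cl-] | intermediate
13 | 2,4,6-trihydroxy-3-methylbenzaldehyde | Cc1c(O)cc(O)c(C=O)c1O | intermediate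
14 | 3-acetyl-2,4,6-trihydroxy-5-methylbenzaldehyde | CC(=O)c1c(O)c(C=O)c(O)c(C)c1O | intermediate
15 | 3-acetyl-2,4,6-tris(benzyloxy)-5-methylbenzaldehyde | CC(=O)c1c(OCc2ccccc2)c(C=O)c(OCc2ccccc2)c(C)c1OCc1ccccc1 | intermediate
16 | 1-[2,4,6-tris(benzyloxy)-3-(hydroxymethyl)-5-methylphenyl]ethan-1-one | CC(=O)c1c(OCc2ccccc2)c(CO)c(OCc2ccccc2)c(C)c1OCc1ccccc1 | intermediate
17 | 1-[2,4,6-tris(benzyloxy)-3-{[6-(benzyloxy)-5-bromo-4-hydroxy-2-methoxy-3-methylphenyl]methyl}-5-methylphenyl]ethan-1-one | COc1c(C)c(O)c(Br)c(OCc2ccccc2)c1Cc1c(OCc2ccccc2)c(C)c(OCc2ccccc2)c(C(C)=O)c1OCc1ccccc1 | intermediate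
18 | bis(trimethylsilyl) derivative of 17: aryl trimethylsilyl ether on the carbon 2 oxygen of ring A and ring B acetyl as its trimethylsilyl enol ether | COc1c(C)c(O[Si](C)(C)C)c(Br)c(OCc2ccccc2)c1Cc1c(OCc2ccccc2)c(C)c(OCc2ccccc2)c(C(=C)O[Si](C)(C)C)c1OCc1ccccc1 | intermediate
19 | aryllithium of 18 with lithium in place of bromine on carbon 1 of ring A | COc1c(C)c(O[Si](C)(C)C)c([Li])c(OCc2ccccc2)c1Cc1c(OCc2ccccc2)c(C)c(OCc2ccccc2)c(C(=C)O[Si](C)(C)C)c1OCc1ccccc1 | intermediate
20 | lithium phenoxide at carbon 2 of ring A with SiMe3 on carbon 1, ring B enol ether retained | COc1c(C)c([O-])c([Si](C)(C)C)c(OCc2ccccc2)c1Cc1c(OCc2ccccc2)c(C)c(OCc2ccccc2)c(C(=C)O[Si](C)(C)C)c1OCc1ccccc1.[Li+] | intermediate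
21 | trimethylsilyl enol ether of 22 | COc1c(C)c(OS(=O)(=O)C(F)(F)F)c([Si](C)(C)C)c(OCc2ccccc2)c1Cc1c(OCc2ccccc2)c(C)c(OCc2ccccc2)c(C(=C)O[Si](C)(C)C)c1OCc1ccccc1 | intermediate
22 | 4-{[3-acetyl-2,4,6-tris(benzyloxy)-5-methylphenyl]methyl}-3-(benzyloxy)-5-methoxy-6-methyl-2-(trimethylsilyl)phenyl trifluoromethanesulfonate | C[Si](C)(C)c1c(OS(=O)(=O)C(F)(F)F)c(C)c(OC)c(Cc2c(OCc3ccccc3)c(C)c(OCc3ccccc3)c(C(C)=O)c2OCc2ccccc2)c1OCc1ccccc1 | intermediate
23 | butanoic acid | CCCC(=O)O | starting material
24 | aryne with the formal triple bond between carbons 1 and 2 of ring A (methyl on carbon 3, methoxy on carbon 4, ring B benzyl group on carbon 5, benzyloxy on carbon 6) | C1#CC(C)=C(OC)C(Cc2c(OCc3ccccc3)c(C)c(OCc3ccccc3)c(C(C)=O)c2OCc2ccccc2)=C1OCc1ccccc1 | intermediate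
25 | 1-[3-{[3-acetyl-2,4,6-tris(benzyloxy)-5-methylphenyl]methyl}-2-(benzyloxy)-6-hydroxy-4-methoxy-5-methylphenyl]butan-1-one | CCCC(=O)c1c(O)c(C)c(OC)c(Cc2c(OCc3ccccc3)c(C)c(OCc3ccccc3)c(C(C)=O)c2OCc2ccccc2)c1OCc1ccccc1 | intermediate
26 | 1-{3-[(3-acetyl-2,4,6-trihydroxy-5-methylphenyl)methyl]-2,6-dihydroxy-4-methoxy-5-methylphenyl}butan-1-one | CCCC(=O)c1c(O)c(C)c(OC)c(Cc2c(O)c(C)c(O)c(C(C)=O)c2O)c1O | target

Total step count: 13. Longest linear sequence: 9 steps (steps 1–5 and 10–13); the ring B branch (steps 6–9) joins at step 10.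

Steps most likely to fail

Step 12. The aryl anion formed after carboxylate addition may be protonated before it reaches the ester carbonyl, leaving only O-arylation. Oxygen may also add at carbon 1 of ring A against the polarisation, or the aryne may be consumed by enolised ring B ketone. Fallback: the acyl group is installed by organolithium acylation, bypassing the aryne. Setting out from 17, the phenol on carbon 2 of ring A is benzylated (BnBr, K2CO3, DMF) to the penta-O-benzyl aryl bromide F1. Its ketone is masked with TBSOTf and Et3N as the silyl enol ether F2. Bromine–lithium exchange (t-BuLi, THF, −78 °C), acylation with N-methoxy-N-methylbutanamide and acidic work-up should give the penta-O-benzyl diketone F3. Hydrogenolysis of all five benzyl ethers (H2, Pd/C) returns to the route at 26.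

Step 11. The alkyllithium may attack silicon of the enol ether or the aryl silyl ether, incomplete enol silylation may expose the ketone to deprotonation or addition, and triflation of the crowded phenoxide may be slow. Fallback: a redox detour keeps any carbonyl out of the lithiation. Setting out from 17, the ketone is reduced (LiAlH4, THF, 0 °C) to the racemic carbinol F4. Hexamethyldisilazane silylates both hydroxyls to give the bis(trimethylsilyl) ether F5, which is used directly. Bromine–lithium exchange with n-BuLi at −78 °C, silyl migration and K2CO3/MeOH work-up should give the 2-silylphenol carbinol F6. Phenol-selective triflation (PhNTf2, Et3N) gives the silyl triflate carbinol F7, and Dess–Martin oxidation returns to the route at 22.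

Step 10. Substitution at the crowded carbon 5 of ring A between two alkoxy groups may be slow, which would let the ring B benzylic cation decay by ether formation or benzyl loss, or the acid may cause loss of the bromine on carbon 1. Fallback: the bridge is made by Negishi coupling. Setting out from 10, iodination with N-iodosuccinimide at the only open position gives the bromo iodo phenol F8. Setting out from 16, MsCl, Et3N and LiCl give the benzylic chloride F9, and Zn with LiCl in THF gives the benzylzinc chloride F10. After deprotonation of F8 with NaH, coupling at the C–I bond with Pd(OAc)2 and SPhos returns to the route at 17.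

Further compounds
F1 | step 12 | 1-[2,4,6-tris(benzyloxy)-3-{[4,6-bis(benzyloxy)-5-bromo-2-methoxy-3-methylphenyl]methyl}-5-methylphenyl]ethan-1-one | COc1c(C)c(OCc2ccccc2)c(Br)c(OCc2ccccc2)c1Cc1c(OCc2ccccc2)c(C)c(OCc2ccccc2)c(C(C)=O)c1OCc1ccccc1
F2 | step 12 | tert-butyldimethylsilyl enol ether of F1 | COc1c(C)c(OCc2ccccc2)c(Br)c(OCc2ccccc2)c1Cc1c(OCc2ccccc2)c(C)c(OCc2ccccc2)c(C(=C)O[Si](C)(C)C(C)(C)C)c1OCc1ccccc1
F3 | step 12 | 1-[3-{[3-acetyl-2,4,6-tris(benzyloxy)-5-methylphenyl]methyl}-2,6-bis(benzyloxy)-4-methoxy-5-methylphenyl]butan-1-one | CCCC(=O)c1c(OCc2ccccc2)c(C)c(OC)c(Cc2c(OCc3ccccc3)c(C)c(OCc3ccccc3)c(C(C)=O)c2OCc2ccccc2)c1OCc1ccccc1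
F4 | step 11 | racemic 1-[2,4,6-tris(benzyloxy)-3-{[6-(benzyloxy)-5-bromo-4-hydroxy-2-methoxy-3-methylphenyl]methyl}-5-methylphenyl]ethan-1-ol | COc1c(C)c(O)c(Br)c(OCc2ccccc2)c1Cc1c(OCc2ccccc2)c(C)c(OCc2ccccc2)c(C(C)O)c1OCc1ccccc1
F5 | step 11 | racemic bis(trimethylsilyl) ether of F4 (phenol and carbinol oxygens) | COc1c(C)c(O[Si](C)(C)C)c(Br)c(OCc2ccccc2)c1Cc1c(OCc2ccccc2)c(C)c(OCc2ccccc2)c(C(C)O[Si](C)(C)C)c1OCc1ccccc1
F6 | step 11 | racemic 3-(benzyloxy)-5-methoxy-6-methyl-2-(trimethylsilyl)phenol carrying at position 4 the [2,4,6-tris(benzyloxy)-3-(1-hydroxyethyl)-5-methylphenyl]methyl group | COc1c(C)c(O)c([Si](C)(C)C)c(OCc2ccccc2)c1Cc1c(OCc2ccccc2)c(C)c(OCc2ccccc2)c(C(C)O)c1OCc1ccccc1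
F7 | step 11 | racemic trifluoromethanesulfonate of F6 at the phenol oxygen | COc1c(C)c(OS(=O)(=O)C(F)(F)F)c([Si](C)(C)C)c(OCc2ccccc2)c1Cc1c(OCc2ccccc2)c(C)c(OCc2ccccc2)c(C(C)O)c1OCc1ccccc1
F8 | step 10 | 3-(benzyloxy)-2-bromo-4-iodo-5-methoxy-6-methylphenol | COc1c(I)c(OCc2ccccc2)c(Br)c(O)c1C
F9 | step 10 | 1-[2,4,6-tris(benzyloxy)-3-(chloromethyl)-5-methylphenyl]ethan-1-one | CC(=O)c1c(OCc2ccccc2)c(CCl)c(OCc2ccccc2)c(C)c1OCc1ccccc1
F10 | step 10 | {[3-acetyl-2,4,6-tris(benzyloxy)-5-methylphenyl]methyl}zinc chloride | CC(=O)c1c(OCc2ccccc2)c(C[Zn]Cl)c(OCc2ccccc2)c(C)c1OCc1ccccc1
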